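Late in the alder and maple runs X stops climbing, so I start from that flat end and reckon back to the two new flasks.

common to all: G 83 mM (held)

| run | D | J | temperature | remark | time |
|---|---|---|---|---|---|
| alder | 0.42 M | 0.42 M | 85 °C | run made earlier |  |
| maple | 0.66 M | 0.66 M | 102 °C | run made earlier |  |
| teal | 0.30 M | 0.30 M | 115 °C |  | 25 h |
| grey | 0.30 M | 0.30 M | 90 °C |  | 25 h |

- alder (time / h: X / %): 20.0: 50.2; 40.0: 52.1; 48.0: 51.4; 72.0: 48.6; 96.0: 50.2; 120: 49.9; 144: 50.8
- maple (time / h: X / %): 3.00: 19.3; 10.0: 49.5; 15.0: 47.6; 25.0: 51.9; 40.0: 47.1; 50.0: 49.9; 60.0: 50.1

(readings scatter by 1 percentage point)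

* the flask that comes out highest in amount of X, in percent of the D and J together charged, or "all alike" when all lie within 1.5 percentage points (teal / grey / all alike)
* X at the end, in percent of the D and J together charged, teal
* X at the end, in percent of the D and J together charged, grey

- L is single-handed; D and J are mirror images of each other, charged as a racemate, each of them at the stated concentration
- at the start none of L is dissolved
- steps under discussion: 2 L -> Z; L + D -> X; L + J -> Q; X <-> Q; D <-> J; G <-> L
- the handed part of L does not stay in what it makes, so the products of the two hands are mirror images too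

The alder readings from 40.0 h on and the maple readings from 10.0 h on average 49.9 %. I freeze this as my late share, the part of the charged D and J that stands as X once X stops changing. Teal and grey each charge 0.30 M of D and of J, so the share asks for c(X) = 0.300 M within 25 h, a pace of 0.0120 M/h. Alder's reading at 20.0 h stands for an average of 0.0211 M/h up to then, which is faster.

That link is weak, since alder held more charge and a pace in M/h may fall with the charge. So I compare times to the flat level instead. The alder readings are flat by 20.0 h and the maple readings by 10.0 h, both shorter than 25 h, and grey is hotter than alder. Teal is hotter than either run, so its early flattening of X is what I watch. I commit to 49.9 % in both flasks, which makes neither of them the higher.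

The forecast gives 50 % for teal and 50 % for grey, calls them all alike, and says “Rates are not limiting”.

The flasks give 50.0 % in teal and 50.0 % in grey, beside my late share of 49.9 %, and the answer to which comes out highest is all alike.

    2 L → Z (k = 6.05 /M/h, Ea = 76.0 kJ/mol)
    L + D → X (k = 11.0 /M/h, Ea = 93.0 kJ/mol)
    L + J → Q (k = 6.73 /M/h, Ea = 87.0 kJ/mol)
    X ⇌ Q (k = 0.303 /h, Ea = 104 kJ/mol)
    D ⇌ J (k = 0.206 /h, Ea = 116 kJ/mol)
    G ⇌ L, rate k6*(csat - [L]) (kL = 2.11 /h)
    (constants at 90 °C)

In teal the relaxation half-life of X and Q by the step X ⇌ Q alone, both ways together, is 0.124 h, far shorter than the 25 h of the run. At that time teal holds X at 50.0 % and Q at 50.0 %, equal shares under thermodynamic control.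

For teal left until 40 h, the late share gives 49.9 % of X. The computed flask gives 50.0 %, with Q at 50.0 %.

The numbers in the tables were computed for an exercise; scatter was added.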